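**Retrosynthetic overview**

- The target is reached from naphthalene-1,4-diol 24 by oxidation, cleavage of the peri methyl ether and ester hydrolysis.
- Feature the plan rests on: carbons C1–C4 of the quinone ring (chromone C8 on C2, hydroxyl on C5) are carried as a four-membered ring. Hydroxycyclobutenone 21 opens to a dienylketene, which closes onto the single free ortho carbon (future C8a) of the 2-methoxy-4-methylphenyl group, forming C1–C8a.
- 21 comes from cyclobutenedione 18 and an aryl Grignard reagent; 18 comes from a dichloroketene [2+2] cycloaddition on 8-ethynylchromone 15, then hydrolysis.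
- 15 comes from aldehyde 14 and 8-allylchromone 11, and 11 from the enaminone cyclisation of hydroxyacetophenone 9. 9 is made from symmetric 2,6-dihydroxy-4-methylacetophenone 4 by mono-allylation, triflation, Claisen rearrangement and carbonylation.
- Ring order: chromone benzene ring (bought), pyranone ring (step 7), four-membered ring (step 11), quinone carbocycle (step 14); the anisyl ring is bought.

Key step: step 14

Assumption: the axis between chromone C8 and quinone C2 is treated as stereochemically undefined, as in the target structure, which carries no stereodescriptor; if rotation is slow the route gives the racemate.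

**Route**

Step 1
Reactants: 1 3,5-dimethoxytoluene
Product: 3 1-(2,6-dimethoxy-4-methylphenyl)ethan-1-one, via aryllithium 2 (not isolated)
Conditions: n-BuLi, THF, 0 °C to rt; then MeC(O)N(OMe)Me, −78 °C to rt; aq. NH4Cl
Reagents that add atoms: N-methoxy-N-methylacetamide, CON(C)C(C)=O
Why: Directed ortho-lithiation removes the ring proton between the two methoxy groups, and acylation of the aryllithium with a Weinreb amide stops at the ketone through the chelated tetrahedral adduct.

Step 2
Reactants: 3 1-(2,6-dimethoxy-4-methylphenyl)ethan-1-one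
Product: 4 1-(2,6-dihydroxy-4-methylphenyl)ethan-1-one
Conditions: BBr3, CH2Cl2, −78 °C to rt; H2O
Reagents that add atoms: none
Why: Lewis-acid aryl methyl ether cleavage with BBr3, assisted by chelation because both methoxy groups are ortho to the carbonyl.

Step 3
Reactants: 4 1-(2,6-dihydroxy-4-methylphenyl)ethan-1-one
Product: 5 1-[2-hydroxy-4-methyl-6-(prop-2-en-1-yloxy)phenyl]ethan-1-one
Conditions: allyl bromide (1.05 equiv), K2CO3, acetone, reflux
Reagents that add atoms: allyl bromide, C=CCBr
Why: Williamson etherification, in which mono-allylation of the symmetric diol should dominate because the remaining hydroxyl is held in a hydrogen bond to the ketone after the first alkylation.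

Step 4
Reactants: 5 1-[2-hydroxy-4-methyl-6-(prop-2-en-1-yloxy)phenyl]ethan-1-one
Product: 6 2-acetyl-5-methyl-3-(prop-2-en-1-yloxy)phenyl trifluoromethanesulfonate
Conditions: Tf2O, pyridine, CH2Cl2, 0 °C
Reagents that add atoms: trifluoromethanesulfonic anhydride, O=S(=O)(OS(=O)(=O)C(F)(F)F)C(F)(F)F
Why: O-sulfonylation of the remaining phenol, which fixes the difference between the two oxygens of the symmetric precursor (one becomes the ring oxygen, the other marks the carboxyl position).

Step 5
Reactants: 6 2-acetyl-5-methyl-3-(prop-2-en-1-yloxy)phenyl trifluoromethanesulfonate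
Product: 8 2-acetyl-3-hydroxy-5-methyl-4-(prop-2-en-1-yl)phenyl trifluoromethanesulfonate, via Claisen dienone 7 (not isolated)
Conditions: 1,2-dichlorobenzene, 180 °C
Reagents that add atoms: none
Why: Aromatic Claisen rearrangement ([3,3]-sigmatropic shift) to the only free ortho carbon followed by enolisation of dienone 7, so the position between oxygen and CH3 is functionalised without a regiochemical choice.

Step 6
Reactants: 8 2-acetyl-3-hydroxy-5-methyl-4-(prop-2-en-1-yl)phenyl trifluoromethanesulfonate
Product: 9 methyl 2-acetyl-3-hydroxy-5-methyl-4-(prop-2-en-1-yl)benzoate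
Conditions: CO (1 atm), Pd(OAc)2, dppp, Et3N, MeOH/DMF, 70 °C
Reagents that add atoms: carbon monoxide, [C-]#[O+]; methanol, CO
Why: Palladium-catalysed alkoxycarbonylation of an aryl triflate (oxidative addition, CO insertion, methanolysis of the acylpalladium), with the bidentate dppp ligand suited to ortho-substituted triflates and the C-allyl group and chelated phenol as spectators.

Step 7
Reactants: 9 methyl 2-acetyl-3-hydroxy-5-methyl-4-(prop-2-en-1-yl)benzoate
Product: 11 methyl 7-methyl-4-oxo-8-(prop-2-en-1-yl)-4H-chromene-5-carboxylate, via enaminone 10 (not isolated)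
Conditions: Me2NCH(OMe)2, toluene, 90 °C; then conc. HCl, CH2Cl2, rt
Reagents that add atoms: N,N-dimethylformamide dimethyl acetal, COC(OC)N(C)C
Why: Enaminone chromone synthesis, in which the acetyl CH3 condenses with the formamide acetal and acid-promoted conjugate addition of the phenol with loss of dimethylamine closes the pyranone ring.

Step 8
Reactants: 11 methyl 7-methyl-4-oxo-8-(prop-2-en-1-yl)-4H-chromene-5-carboxylate
Product: 12 methyl 7-methyl-4-oxo-8-[(E)-prop-1-en-1-yl]-4H-chromene-5-carboxylate
Conditions: RuHCl(CO)(PPh3)3 (cat.), toluene, 90 °C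
Reagents that add atoms: none
Why: Ruthenium hydride-catalysed olefin isomerisation (hydrometalation then β-hydride elimination) moves the double bond next to the arene under neutral conditions that the chromone tolerates; any Z isomer converges in step 9.

Step 9
Reactants: 12 methyl 7-methyl-4-oxo-8-[(E)-prop-1-en-1-yl]-4H-chromene-5-carboxylate
Product: 14 methyl 8-formyl-7-methyl-4-oxo-4H-chromene-5-carboxylate, via diol 13 (not isolated)
Conditions: OsO4 (cat.), NaIO4, 2,6-lutidine, dioxane/H2O, rt
Reagents that add atoms: sodium periodate, [Na+].[O-]I(=O)(=O)=O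
Why: Lemieux–Johnson oxidation, in which the electron-rich propenyl double bond is dihydroxylated much faster than the vinylogous-ester C2=C3 bond of the chromone and periodate cleaves diol 13 to the aryl aldehyde.

Step 10
Reactants: 14 methyl 8-formyl-7-methyl-4-oxo-4H-chromene-5-carboxylate
Product: 15 methyl 8-ethynyl-7-methyl-4-oxo-4H-chromene-5-carboxylate
Conditions: dimethyl (1-diazo-2-oxopropyl)phosphonate, K2CO3, MeOH, 0 °C to rt
Reagents that add atoms: dimethyl (1-diazo-2-oxopropyl)phosphonate, CC(=O)C(=[N+]=[N-])P(=O)(OC)OC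
Why: Ohira–Bestmann homologation, in which the diazomethylphosphonate anion formed in the flask adds to the non-enolisable aldehyde and loss of phosphate and N2 gives an alkylidene carbene that rearranges by 1,2-shift to the terminal alkyne.

Step 11
Reactants: 15 methyl 8-ethynyl-7-methyl-4-oxo-4H-chromene-5-carboxylate; 16 trichloroacetyl chloride
Product: 17 methyl 8-(4,4-dichloro-3-oxocyclobut-1-en-1-yl)-7-methyl-4-oxo-4H-chromene-5-carboxylate
Conditions: Zn–Cu couple, DME/Et2O, rt
Reagents that add atoms: none
Why: [2+2] cycloaddition of dichloroketene (from zinc dechlorination of 16) with a terminal arylalkyne, the ketene carbonyl carbon bonding to the terminal alkyne carbon, with DME binding ZnCl2 so that chlorine migration in the adduct is suppressed.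

Step 12
Reactants: 17 methyl 8-(4,4-dichloro-3-oxocyclobut-1-en-1-yl)-7-methyl-4-oxo-4H-chromene-5-carboxylate
Product: 18 methyl 8-(3,4-dioxocyclobut-1-en-1-yl)-7-methyl-4-oxo-4H-chromene-5-carboxylate
Conditions: AgOCOCF3, MeCN/H2O, rt to 50 °C
Reagents that add atoms: water, O
Why: Silver-assisted hydrolysis of the allylic gem-dichloride, in which chloride abstraction gives a chlorine-stabilised cyclobutenyl cation that water captures and the chlorohydrin loses HCl to the 1,2-dione (gem-dihalide hydrolysis as used for strained four-ring diones).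

Step 13
Reactants: 18 methyl 8-(3,4-dioxocyclobut-1-en-1-yl)-7-methyl-4-oxo-4H-chromene-5-carboxylate; 19 2-bromo-5-methylanisole
Product: 21 methyl 8-[3-hydroxy-3-(2-methoxy-4-methylphenyl)-4-oxocyclobut-1-en-1-yl]-7-methyl-4-oxo-4H-chromene-5-carboxylate (racemic), via aryl Grignard reagent 20 (not isolated)
Conditions: 19, Mg, THF, rt; then added to 18 (1.05 equiv of 20), THF, −78 °C; aq. NH4Cl
Reagents that add atoms: none
Why: Grignard 1,2-addition to the strained dione, expected at the carbonyl flanked by the ring CH because the carbonyl beside the chromonyl-bearing carbon is screened on both faces by the twisted 2,6-disubstituted chromone (7-methyl and ring oxygen) and the pyranone carbonyl and ester are far slower at −78 °C; the carbinol centre forms as a racemate and is destroyed in step 14.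

Step 14
Reactants: 21 methyl 8-[3-hydroxy-3-(2-methoxy-4-methylphenyl)-4-oxocyclobut-1-en-1-yl]-7-methyl-4-oxo-4H-chromene-5-carboxylate (racemic)
Product: 24 methyl 8-(1,4-dihydroxy-5-methoxy-7-methylnaphthalen-2-yl)-7-methyl-4-oxo-4H-chromene-5-carboxylate, via dienylketene 22 (not isolated), via 8aH-naphthalenone 23 (not isolated)
Conditions: p-xylene (degassed), 138 °C, Ar
Reagents that add atoms: none
Why: Heating cleaves the C(=O)–C(OH) bond of the cyclobutenone by thermal 4π conrotatory electrocyclic opening to dienylketene 22, the donor hydroxyl turning outward so that the anisyl ring ends up cis to the ketene. The ketene carbon then bonds to the unsubstituted ortho carbon of the anisyl ring in a 6π electrocyclisation that closes the six-membered carbocycle (naphthalene C1–C8a), and 8aH-naphthalenone 23 aromatises by proton shift to the 1,4-diol. The closest known reaction type is the Moore rearrangement of 4-aryl-4-hydroxycyclobutenones to 1,4-naphthohydroquinones. No stereocentre is created, since the carbinol centre of 21 and the transient C8a centre of 23 are both lost. Regiochemistry is fixed because the other ortho carbon carries OCH3, the chromonyl group already sits on the carbon that becomes C2, and the carbinol carbon becomes C4 beside the methoxy-bearing ring carbon; the torquoselectivity needed for closure is secured by the free hydroxyl.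

Step 15
Reactants: 24 methyl 8-(1,4-dihydroxy-5-methoxy-7-methylnaphthalen-2-yl)-7-methyl-4-oxo-4H-chromene-5-carboxylate
Product: 25 methyl 8-(5-methoxy-7-methyl-1,4-dioxo-1,4-dihydronaphthalen-2-yl)-7-methyl-4-oxo-4H-chromene-5-carboxylate
Conditions: Ag2O, MgSO4, CH2Cl2, rt
Reagents that add atoms: none
Why: Two-electron dehydrogenation of a 1,4-hydroquinone to the quinone with Ag2O, which leaves the chromone and ester untouched.

Step 16
Reactants: 25 methyl 8-(5-methoxy-7-methyl-1,4-dioxo-1,4-dihydronaphthalen-2-yl)-7-methyl-4-oxo-4H-chromene-5-carboxylate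
Product: 26 methyl 8-(5-hydroxy-7-methyl-1,4-dioxo-1,4-dihydronaphthalen-2-yl)-7-methyl-4-oxo-4H-chromene-5-carboxylate
Conditions: BCl3, CH2Cl2, −78 to 0 °C; H2O
Reagents that add atoms: none
Why: Chelation-controlled ether cleavage, in which BCl3 binds between the peri methoxy oxygen and the C4 quinone carbonyl and removes only this methyl group while the methyl ester survives at low temperature.

Step 17
Reactants: 26 methyl 8-(5-hydroxy-7-methyl-1,4-dioxo-1,4-dihydronaphthalen-2-yl)-7-methyl-4-oxo-4H-chromene-5-carboxylate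
Product: 27 8-(5-hydroxy-7-methyl-1,4-dioxo-1,4-dihydronaphthalen-2-yl)-7-methyl-4-oxo-4H-chromene-5-carboxylic acid
Conditions: H2SO4, AcOH/H2O, 100 °C
Reagents that add atoms: water, O
Why: Acid-catalysed ester hydrolysis (acyl–oxygen cleavage), chosen because the chromone and hydroxyquinone units are base-labile but stable to hot aqueous acid with a non-nucleophilic counter-ion.

**Compound list**

1 | 3,5-dimethoxytoluene | COc1cc(C)cc(OC)c1 | starting material
2 | (2,6-dimethoxy-4-methylphenyl)lithium | [Li]c1c(OC)cc(C)cc1OC | intermediate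
3 | 1-(2,6-dimethoxy-4-methylphenyl)ethan-1-one | CC(=O)c1c(OC)cc(C)cc1OC | intermediate
4 | 1-(2,6-dihydroxy-4-methylphenyl)ethan-1-one | CC(=O)c1c(O)cc(C)cc1O | intermediate
5 | 1-[2-hydroxy-4-methyl-6-(prop-2-en-1-yloxy)phenyl]ethan-1-one | CC(=O)c1c(O)cc(C)cc1OCC=C | intermediate
6 | 2-acetyl-5-methyl-3-(prop-2-en-1-yloxy)phenyl trifluoromethanesulfonate | CC(=O)c1c(OCC=C)cc(C)cc1OS(=O)(=O)C(F)(F)F | intermediate
7 | 2-acetyl-5-methyl-3-oxo-4-(prop-2-en-1-yl)cyclohexa-1,5-dien-1-yl trifluoromethanesulfonate (racemic Claisen dienone) | CC(=O)C1=C(OS(=O)(=O)C(F)(F)F)C=C(C)C(CC=C)C1=O | intermediate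
8 | 2-acetyl-3-hydroxy-5-methyl-4-(prop-2-en-1-yl)phenyl trifluoromethanesulfonate | CC(=O)c1c(O)c(CC=C)c(C)cc1OS(=O)(=O)C(F)(F)F | intermediate
9 | methyl 2-acetyl-3-hydroxy-5-methyl-4-(prop-2-en-1-yl)benzoate | COC(=O)c1cc(C)c(CC=C)c(O)c1C(C)=O | intermediate
10 | methyl 2-[(E)-3-(dimethylamino)prop-2-enoyl]-3-hydroxy-5-methyl-4-(prop-2-en-1-yl)benzoate | COC(=O)c1cc(C)c(CC=C)c(O)c1C(=O)/C=C/N(C)C | intermediate
11 | methyl 7-methyl-4-oxo-8-(prop-2-en-1-yl)-4H-chromene-5-carboxylate | COC(=O)c1cc(C)c(CC=C)c2occc(=O)c12 | intermediate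
12 | methyl 7-methyl-4-oxo-8-[(E)-prop-1-en-1-yl]-4H-chromene-5-carboxylate | COC(=O)c1cc(C)c(/C=C/C)c2occc(=O)c12 | intermediate
13 | methyl 8-(1,2-dihydroxypropyl)-7-methyl-4-oxo-4H-chromene-5-carboxylate (racemic, configuration not controlled) | COC(=O)c1cc(C)c(C(O)C(C)O)c2occc(=O)c12 | intermediate
14 | methyl 8-formyl-7-methyl-4-oxo-4H-chromene-5-carboxylate | COC(=O)c1cc(C)c(C=O)c2occc(=O)c12 | intermediate
15 | methyl 8-ethynyl-7-methyl-4-oxo-4H-chromene-5-carboxylate | COC(=O)c1cc(C)c(C#C)c2occc(=O)c12 | intermediate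
16 | trichloroacetyl chloride | O=C(Cl)C(Cl)(Cl)Cl | starting material
17 | methyl 8-(4,4-dichloro-3-oxocyclobut-1-en-1-yl)-7-methyl-4-oxo-4H-chromene-5-carboxylate | COC(=O)c1cc(C)c(C2=CC(=O)C2(Cl)Cl)c2occc(=O)c12 | intermediate
18 | methyl 8-(3,4-dioxocyclobut-1-en-1-yl)-7-methyl-4-oxo-4H-chromene-5-carboxylate | COC(=O)c1cc(C)c(C2=CC(=O)C2=O)c2occc(=O)c12 | intermediate
19 | 2-bromo-5-methylanisole | COc1cc(C)ccc1Br | starting material
20 | (2-methoxy-4-methylphenyl)magnesium bromide | COc1cc(C)ccc1[Mg]Br | intermediate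
21 | methyl 8-[3-hydroxy-3-(2-methoxy-4-methylphenyl)-4-oxocyclobut-1-en-1-yl]-7-methyl-4-oxo-4H-chromene-5-carboxylate (racemic) | COC(=O)c1cc(C)c(C2=CC(O)(c3ccc(C)cc3OC)C2=O)c2occc(=O)c12 | intermediate
22 | methyl 8-[(3E)-4-hydroxy-4-(2-methoxy-4-methylphenyl)-1-oxobuta-1,3-dien-2-yl]-7-methyl-4-oxo-4H-chromene-5-carboxylate | COC(=O)c1cc(C)c(C(=C=O)/C=C(/O)c3ccc(C)cc3OC)c2occc(=O)c12 | intermediate
23 | methyl 8-(4-hydroxy-5-methoxy-7-methyl-1-oxo-1,8a-dihydronaphthalen-2-yl)-7-methyl-4-oxo-4H-chromene-5-carboxylate (racemic) | COC(=O)c1cc(C)c(C3=CC(O)=C4C(OC)=CC(C)=CC4C3=O)c2occc(=O)c12 | intermediate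
24 | methyl 8-(1,4-dihydroxy-5-methoxy-7-methylnaphthalen-2-yl)-7-methyl-4-oxo-4H-chromene-5-carboxylate | COC(=O)c1cc(C)c(-c2cc(O)c3c(OC)cc(C)cc3c2O)c2occc(=O)c12 | intermediate
25 | methyl 8-(5-methoxy-7-methyl-1,4-dioxo-1,4-dihydronaphthalen-2-yl)-7-methyl-4-oxo-4H-chromene-5-carboxylate | COC(=O)c1cc(C)c(C2=CC(=O)c3c(OC)cc(C)cc3C2=O)c2occc(=O)c12 | intermediate
26 | methyl 8-(5-hydroxy-7-methyl-1,4-dioxo-1,4-dihydronaphthalen-2-yl)-7-methyl-4-oxo-4H-chromene-5-carboxylate | COC(=O)c1cc(C)c(C2=CC(=O)c3c(O)cc(C)cc3C2=O)c2occc(=O)c12 | intermediate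
27 | 8-(5-hydroxy-7-methyl-1,4-dioxo-1,4-dihydronaphthalen-2-yl)-7-methyl-4-oxo-4H-chromene-5-carboxylic acid | Cc1cc(O)c2c(c1)C(=O)C(c1c(C)cc(C(=O)O)c3c(=O)ccoc13)=CC2=O | target

**Totals**

Total step count: 17. Longest linear sequence: 17 steps (1 to 27); the aryl Grignard reagent is made inside step 13.

**Steps most likely to fail**

Step 12. The hydrolysis may be diverted by migration of chlorine to the vinylic carbon before ionisation, or by capture of water at the CH terminus of the allyl cation. The cycloaddition of step 11 that feeds it may also be slow on an alkyne whose aryl group carries a para ester. The fallback sets out from alkyne 15 and replaces steps 11 and 12. Thermal radical [2+2] cycloaddition with chlorotrifluoroethylene (FC(F)=C(F)Cl, sealed tube, 120 °C) should give methyl 8-(4-chloro-3,3,4-trifluorocyclobut-1-en-1-yl)-7-methyl-4-oxo-4H-chromene-5-carboxylate F1. Brief heating of this in concentrated H2SO4 at 90 °C hydrolyses both halogenated carbons and comes back to the route at dione 18.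

Step 13. The Grignard reagent may attack the carbonyl next to the chromonyl-bearing carbon, which would lead to the regioisomeric quinone, or may react with the pyranone. The fallback sets out from dichloride 17, where the masked carbonyl is fixed by construction. Silver-assisted methanolysis (AgOTf, MeOH, 2,6-lutidine) should give methyl 8-(4,4-dimethoxy-3-oxocyclobut-1-en-1-yl)-7-methyl-4-oxo-4H-chromene-5-carboxylate F2. Reagent 20 can then add only to the single four-ring ketone, giving methyl 8-[3-hydroxy-4,4-dimethoxy-3-(2-methoxy-4-methylphenyl)cyclobut-1-en-1-yl]-7-methyl-4-oxo-4H-chromene-5-carboxylate F3. Mild acetal hydrolysis (oxalic acid on wet silica, CH2Cl2) comes back to the route at 21.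

Step 14. A share of the ring opening may proceed with inward rotation of the hydroxyl, or the free hydroxyl may trap the ketene, so that a butenolide forms in place of the carbocycle. The fallback sets out from 21 and blocks the hydroxyl. Silylation (Me3SiCl, imidazole, DMF) should give methyl 8-{3-(2-methoxy-4-methylphenyl)-4-oxo-3-[(trimethylsilyl)oxy]cyclobut-1-en-1-yl}-7-methyl-4-oxo-4H-chromene-5-carboxylate F4. Thermolysis in toluene at 110 °C should give methyl 8-{1-hydroxy-5-methoxy-7-methyl-4-[(trimethylsilyl)oxy]naphthalen-2-yl}-7-methyl-4-oxo-4H-chromene-5-carboxylate F5. Oxidative desilylation with (NH4)2Ce(NO3)6 in MeCN/H2O at 0 °C comes back to the route at quinone 25.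

**Further compounds**

F1 | step 12 | methyl 8-(4-chloro-3,3,4-trifluorocyclobut-1-en-1-yl)-7-methyl-4-oxo-4H-chromene-5-carboxylate (racemic) | COC(=O)c1cc(C)c(C2=CC(F)(F)C2(F)Cl)c2occc(=O)c12
F2 | step 13 | methyl 8-(4,4-dimethoxy-3-oxocyclobut-1-en-1-yl)-7-methyl-4-oxo-4H-chromene-5-carboxylate | COC(=O)c1cc(C)c(C2=CC(=O)C2(OC)OC)c2occc(=O)c12
F3 | step 13 | methyl 8-[3-hydroxy-4,4-dimethoxy-3-(2-methoxy-4-methylphenyl)cyclobut-1-en-1-yl]-7-methyl-4-oxo-4H-chromene-5-carboxylate (racemic) | COC(=O)c1cc(C)c(C2=CC(O)(c3ccc(C)cc3OC)C2(OC)OC)c2occc(=O)c12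
F4 | step 14 | methyl 8-{3-(2-methoxy-4-methylphenyl)-4-oxo-3-[(trimethylsilyl)oxy]cyclobut-1-en-1-yl}-7-methyl-4-oxo-4H-chromene-5-carboxylate (racemic) | COC(=O)c1cc(C)c(C2=CC(O[Si](C)(C)C)(c3ccc(C)cc3OC)C2=O)c2occc(=O)c12
F5 | step 14 | methyl 8-{1-hydroxy-5-methoxy-7-methyl-4-[(trimethylsilyl)oxy]naphthalen-2-yl}-7-methyl-4-oxo-4H-chromene-5-carboxylate | COC(=O)c1cc(C)c(-c2cc(O[Si](C)(C)C)c3c(OC)cc(C)cc3c2O)c2occc(=O)c12
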